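Ring A (C10, C1–C5) is built last, on the ring B atoms C5 and C10 of a complete BCD tricycle. C5 is a CH hub between two quaternary carbons that each carry a carboxyl (C4–C19, C10–C20), so both flanking carbons are ester enolate carbons. In one flask an acetate enolate (C4, C19) adds to C5 of a C5=C10 cyclopentene ester, the C10 enolate is alkylated on the opposite face by 1-chloro-3-iodopropane (C1–C3), and the C4 enolate then displaces chloride. Three C–C bonds, C5, C10 and the trans A/B fusion arise together. The precursor is a tricyclic enoate containing no ring A carbon except C5 and C10. Methylation then sets C4.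

Key step: step 12

Remark: intermediates are described with gibberellane numbering (ring A C1–C5, C10; ring B C5, C6, C8, C9, C10; ring C C8, C9, C11–C14; ring D C8, C13–C16; C7 on C6; C17 on C16; C18 and C19 on C4; C20 on C10). β is the face of the hydrogens on C5 and C9 and of C7 and C15; α is the face of C19, C20, C11 and C14. Compounds 1, 2, 6, 10, 19, 20 and the reagents named are assumed to be commercial.

Step 1
Reactants: 1 1,4-dioxaspiro[4.4]nonan-7-one; 2 RAMP [(R)-1-amino-2-(methoxymethyl)pyrrolidine]
Product: 3 RAMP hydrazone of 1,4-dioxaspiro[4.4]nonan-7-one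
Conditions: neat, 60 °C
Reagents that add atoms: none
Why: Hydrazone formation between the ketone and the N-amino auxiliary needs no acid, so the ketal should survive; no stereocenter is formed.

Step 2
Reactants: 3 RAMP hydrazone of 1,4-dioxaspiro[4.4]nonan-7-one
Product: 4 RAMP hydrazone of (R)-8-[(triisopropylsilyloxy)methyl]-1,4-dioxaspiro[4.4]nonan-7-one
Conditions: LiN(iPr)2, THF, 0 °C; then iPr3SiOCH2Cl, −100 → −20 °C
Reagents that add atoms: (triisopropylsiloxy)methyl chloride, ClCO[Si](C(C)C)(C(C)C)C(C)C
Why: Asymmetric RAMP-hydrazone alkylation: the azaenolate should form at the α-CH2 remote from the ketal (the other α position is neopentyl-like), and the lithium-chelated azaenolate is alkylated by the α-chloro ether on the face fixed by the (R)-auxiliary, which sets C6 with its C7 substituent.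

Step 3
Reactants: 4 RAMP hydrazone of (R)-8-[(triisopropylsilyloxy)methyl]-1,4-dioxaspiro[4.4]nonan-7-one
Product: 5 (R)-8-[(triisopropylsilyloxy)methyl]-1,4-dioxaspiro[4.4]nonan-7-one
Conditions: CuCl2, THF/H2O (pH 7 phosphate buffer), rt
Reagents that add atoms: water, O
Why: Copper-assisted hydrolysis of the hydrazone at neutral pH should free the ketone and the auxiliary without epimerising the α stereocenter or opening the ketal.

Step 4
Reactants: 5 (R)-8-[(triisopropylsilyloxy)methyl]-1,4-dioxaspiro[4.4]nonan-7-one; 6 propargyl bromide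
Product: 9 (S)-4-[(triisopropylsilyloxy)methyl]-3-(prop-2-yn-1-yl)cyclopent-2-en-1-one, via tertiary propargyl carbinol 7 (not isolated), via beta-hydroxy ketone 8 (not isolated)
Conditions: Zn, THF, 0 °C → rt; then 2 M HCl, THF, rt
Reagents that add atoms: water, O
Why: Zinc Barbier propargylation (attack anti to the CH2OTIPS group; this carbinol center is lost again), then acid hydrolysis of the ketal and dehydration of the aldol-type β-hydroxy ketone through its enol, should give the conjugated enone in a ketal version of the Stork–Danheiser transposition that leaves C6 untouched.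

Step 5
Reactants: 10 methyl vinyl ketone
Product: 11 2-(tert-butyldimethylsilyloxy)buta-1,3-diene
Conditions: tBuMe2SiOTf, Et3N, Et2O, 0 °C
Reagents that add atoms: tert-butyldimethylsilyl trifluoromethanesulfonate, CC(C)(C)[Si](C)(C)OS(=O)(=O)C(F)(F)F
Why: Soft enolisation and O-silylation of the methyl ketone gives the silyl dienol ether; no stereocenter is formed.

Step 6
Reactants: 9 (S)-4-[(triisopropylsilyloxy)methyl]-3-(prop-2-yn-1-yl)cyclopent-2-en-1-one; 11 2-(tert-butyldimethylsilyloxy)buta-1,3-diene
Product: 12 BC keto silyl enol ether (C10=O; C12=C13–OTBS; 8β-propargyl; 6β-CH2OTIPS; 9β-H)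
Conditions: AlBr3/AlMe3 (5:1, 30 mol%), toluene/CH2Cl2, −10 °C
Reagents that add atoms: none
Why: Lewis acid-promoted Diels–Alder reaction of a β,β-disubstituted enone: the nucleophilic CH2 terminus next to C–OSi bonds to the β carbon C8 (so oxygen ends on C13), and the diene adds to the enone face opposite the C6 CH2OTIPS group, which sets the C8 quaternary center (C14 α, C15 β) and, by suprafacial addition, the cis B/C fusion with the C9 hydrogen β.

Step 7
Reactants: 12 BC keto silyl enol ether
Product: 14 BC hydroxy ketone (10α-OH; C13=O; 8β-propargyl; 6β-CH2OTIPS), via C10 alcohol 13 (not isolated)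
Conditions: NaBH4, EtOH, 0 °C; then 1 M HCl, THF, rt
Reagents that add atoms: none
Why: Hydride reduction of the cyclopentanone from the convex β face (temporary 10α-OH) masks C10 against the electron-transfer step that follows, and dilute acid then hydrolyses the silyl enol ether to the C13 ketone.

Step 8
Reactants: 14 BC hydroxy ketone
Product: 15 BCD diol (13-OH; 16-methylene; 10α-OH; 6β-CH2OTIPS)
Conditions: SmI2, HMPA, t-BuOH, THF, 0 °C
Reagents that add atoms: none
Why: SmI2-mediated ketyl–alkyne radical cyclisation (5-exo-dig) bonds C13 to C16 and, after reduction and protonation of the vinyl radical, should give the bicyclo[3.2.1]octane with the bridgehead tertiary alcohol and the exocyclic methylene; the C13 configuration is dictated by the bridge geometry.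

Step 9
Reactants: 15 BCD diol
Product: 16 BCD ketol (C10=O; 13-OH; 16-methylene; 6β-CH2OTIPS)
Conditions: Dess–Martin periodinane, CH2Cl2, rt
Reagents that add atoms: none
Why: Dess–Martin oxidation returns the secondary C10 alcohol to the ketone, while the tertiary bridgehead alcohol cannot be oxidised.

Step 10
Reactants: 16 BCD ketol
Product: 17 BCD enol triflate (C5=C10–OTf; 13-OH)
Conditions: LiN(iPr)2 (2.2 equiv), THF, −78 °C; then PhNTf2, −78 → 0 °C
Reagents that add atoms: N-phenylbis(trifluoromethanesulfonimide), O=S(=O)(N(c1ccccc1)S(=O)(=O)C(F)(F)F)C(F)(F)F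
Why: Kinetic enolate formation at the C5 methylene (not at the C9 ring-fusion methine) and O-sulfonylation with PhNTf2 should give the C5=C10 enol triflate, the first equivalent of base parking the hindered tertiary alcohol as its unreactive lithium alkoxide.

Step 11
Reactants: 17 BCD enol triflate
Product: 18 BCD enoate (C5=C10; C20 on C10 as 2-(trimethylsilyl)ethyl ester; 13-OH; 6β-CH2OTIPS)
Conditions: Pd(OAc)2, dppp, CO (1 atm), Me3SiCH2CH2OH, Et3N, DMF, 60 °C
Reagents that add atoms: carbon monoxide, [C-]#[O+]; 2-(trimethylsilyl)ethanol, C[Si](C)(C)CCO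
Why: Palladium-catalysed alkoxycarbonylation of the enol triflate (oxidative addition, CO insertion, alcoholysis) introduces C20 as a fluoride-labile ester on the C5=C10 double bond.

Step 12
Reactants: 18 BCD enoate; 19 2-(trimethylsilyl)ethyl acetate; 20 1-chloro-3-iodopropane
Product: 23 ABCD diester (4α-H; 4β-CO2CH2CH2SiMe3; 10α-CO2CH2CH2SiMe3; 5β-H; 13-OH; 6β-CH2OTIPS), via Michael adduct enolate 21 (not isolated), via chloropropyl diester alkoxide 22 (not isolated)
Conditions: 19, LiN(iPr)2, THF, −78 °C; add 18 (pre-treated with 1 equiv LiN(iPr)2 at −78 °C); then 20, HMPA, −78 → −30 °C; then LiN(iPr)2, −78 °C → rt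
Reagents that add atoms: none
Why: The lithium enolate of 19 adds 1,4 to the C5=C10 enoate (C4–C5 bond), the resulting C10 ester enolate 21 is C-alkylated by the iodide end of 20 (C10–C1 bond, 22), and a further equivalent of base forms the C4 ester enolate, which displaces chloride (C3–C4 bond). The closest known reaction type is the three-component conjugate addition–enolate alkylation of cycloalkene esters followed by intramolecular ester enolate alkylation (a Michael-initiated ring-closure sequence). Ring A closes in the 6-exo-tet mode through a chair-like transition state. C5 is set by attack of the donor on the α face, anti to the adjacent C6 CH2OTIPS group; C10 is set by alkylation on the β face, anti to the new C5 side chain and to C11, which gives the trans A/B fusion that a closure onto a trigonal C5 or C10 could not deliver; C4 should close with the ester equatorial (the C5 hydrogen eclipsing the enolate, which avoids allylic 1,3-strain) and is re-enolised in step 13. The step needs 1,4- over 1,2-addition, C-alkylation at C10 before any enolate forms at C4, and deprotonation only at C4 in the last stage; the ester acceptor, the primary iodide, the quaternary C10 and the absence of an acidifying group at C7 secure these, and the bridgehead lithium alkoxide is too hindered to be alkylated.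

Step 13
Reactants: 23 ABCD diester
Product: 24 methylated ABCD diester (4β-CH3; 4α-CO2CH2CH2SiMe3; 10α-CO2CH2CH2SiMe3; 13-OH; 6β-CH2OTIPS)
Conditions: LiN(iPr)2 (2.5 equiv), THF/HMPA, −78 → −40 °C; then MeI
Reagents that add atoms: iodomethane, CI
Why: Ester enolate alkylation: the exocyclic C4 enolate should be methylated on the equatorial β face because the axial C20 ester on C10 shields the α face (1,3-diaxial), so C18 becomes β and the C19 ester ends axial and α, cis to C20.

Step 14
Reactants: 24 methylated ABCD diester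
Product: 25 7,13-dihydroxy 19,20-diacid (C7 as CH2OH; free C19 and C20 acids)
Conditions: Bu4NF, THF, 40 °C; then dilute HCl
Reagents that add atoms: none
Why: Fluoride-mediated desilylation: fluoride attacks silicon, so both hindered 2-(trimethylsilyl)ethyl esters fragment with loss of ethylene without attack at the carbonyl groups, and the primary TIPS ether is cleaved in the same operation.

Step 15
Reactants: 25 7,13-dihydroxy 19,20-diacid
Product: 26 target gibberellin (ent-13-hydroxygibberell-16-ene-7,19,20-trioic acid)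
Conditions: TEMPO (cat.), PhI(OAc)2, MeCN/H2O, rt
Reagents that add atoms: water, O
Why: Nitroxyl-catalysed oxidation of the primary alcohol through the aldehyde hydrate to the acid should leave the tertiary alcohol and the 1,1-disubstituted alkene untouched and keep C6 in the β-carboxyl configuration, which is expected to be the thermodynamically preferred one.

Compound list

1 | 1,4-dioxaspiro[4.4]nonan-7-one | O=C1CCC2(C1)OCCO2 | starting material
2 | RAMP, (R)-1-amino-2-(methoxymethyl)pyrrolidine | COC[C@H]1CCCN1N | starting material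
3 | RAMP hydrazone of 1,4-dioxaspiro[4.4]nonan-7-one | COC[C@H]1CCCN1N=C1CCC2(C1)OCCO2 | intermediate
4 | RAMP hydrazone of (R)-8-[(triisopropylsilyloxy)methyl]-1,4-dioxaspiro[4.4]nonan-7-one | COC[C@H]1CCCN1N=C1CC2(OCCO2)C[C@@H]1CO[Si](C(C)C)(C(C)C)C(C)C | intermediate
5 | (R)-8-[(triisopropylsilyloxy)methyl]-1,4-dioxaspiro[4.4]nonan-7-one | O=C1CC2(OCCO2)C[C@@H]1CO[Si](C(C)C)(C(C)C)C(C)C | intermediate
6 | propargyl bromide (3-bromoprop-1-yne) | BrCC#C | starting material
7 | (8R)-7-(prop-2-yn-1-yl)-8-[(triisopropylsilyloxy)methyl]-1,4-dioxaspiro[4.4]nonan-7-ol, propargyl trans to CH2OTIPS | C#CC[C@@]1(O)CC2(OCCO2)C[C@@H]1CO[Si](C(C)C)(C(C)C)C(C)C | intermediate (not isolated)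
8 | (4R)-3-hydroxy-3-(prop-2-yn-1-yl)-4-[(triisopropylsilyloxy)methyl]cyclopentan-1-one, OH cis to CH2OTIPS | C#CC[C@@]1(O)CC(=O)C[C@@H]1CO[Si](C(C)C)(C(C)C)C(C)C | intermediate (not isolated)
9 | (S)-4-[(triisopropylsilyloxy)methyl]-3-(prop-2-yn-1-yl)cyclopent-2-en-1-one | C#CCC1=CC(=O)C[C@@H]1CO[Si](C(C)C)(C(C)C)C(C)C | intermediate
10 | methyl vinyl ketone (but-3-en-2-one) | CC(=O)C=C | starting material
11 | 2-(tert-butyldimethylsilyloxy)buta-1,3-diene | C=CC(=C)O[Si](C)(C)C(C)(C)C | intermediate
12 | BC keto silyl enol ether: cis-fused bicyclo[4.3.0]nonene, ring B cyclopentanone (C10=O), ring C with C12=C13 and OTBS on C13, 8β-propargyl, 6β-CH2OTIPS, 9β-H | C#CC[C@]12CC(O[Si](C)(C)C(C)(C)C)=CC[C@H]1C(=O)C[C@@H]2CO[Si](C(C)C)(C(C)C)C(C)C | intermediate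
13 | 10α-alcohol of 12 with the silyl enol ether intact | C#CC[C@]12CC(O[Si](C)(C)C(C)(C)C)=CC[C@H]1[C@@H](O)C[C@@H]2CO[Si](C(C)C)(C(C)C)C(C)C | intermediate (not isolated)
14 | BC hydroxy ketone: 10α-OH, C13 ketone, 8β-propargyl, 6β-CH2OTIPS, 9β-H | C#CC[C@]12CC(=O)CC[C@H]1[C@@H](O)C[C@@H]2CO[Si](C(C)C)(C(C)C)C(C)C | intermediate
15 | BCD diol: bicyclo[3.2.1]octane C/D unit with 13-OH and 16(17)-methylene, 10α-OH, 6β-CH2OTIPS | C=C1C[C@]23C[C@@]1(O)CC[C@H]2[C@@H](O)C[C@@H]3CO[Si](C(C)C)(C(C)C)C(C)C | intermediate
16 | BCD ketol: C10 ketone, 13-OH, 16(17)-methylene, 6β-CH2OTIPS | C=C1C[C@]23C[C@@]1(O)CC[C@H]2C(=O)C[C@@H]3CO[Si](C(C)C)(C(C)C)C(C)C | intermediate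
17 | BCD enol triflate: C5=C10 with OTf on C10, 13-OH | C=C1C[C@]23C[C@@]1(O)CC[C@H]2C(OS(=O)(=O)C(F)(F)F)=C[C@@H]3CO[Si](C(C)C)(C(C)C)C(C)C | intermediate
18 | BCD enoate: C5=C10 with C20 on C10 as 2-(trimethylsilyl)ethyl ester, 13-OH, 6β-CH2OTIPS | C=C1C[C@]23C[C@@]1(O)CC[C@H]2C(C(=O)OCC[Si](C)(C)C)=C[C@@H]3CO[Si](C(C)C)(C(C)C)C(C)C | intermediate
19 | 2-(trimethylsilyl)ethyl acetate | CC(=O)OCC[Si](C)(C)C | starting material
20 | 1-chloro-3-iodopropane | ClCCCI | starting material
21 | dilithium salt (C10 ester enolate and 13-alkoxide) of the Michael adduct with 5α-CH2CO2CH2CH2SiMe3, 5β-H | [Li+].[Li+].C=C1C[C@]23C[C@@]1([O-])CC[C@H]2C(=C([O-])OCC[Si](C)(C)C)[C@@H](CC(=O)OCC[Si](C)(C)C)[C@@H]3CO[Si](C(C)C)(C(C)C)C(C)C | intermediate (not isolated)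
22 | lithium 13-alkoxide of the diester with 10β-(3-chloropropyl), 10α-ester, 5α-CH2CO2CH2CH2SiMe3 | [Li+].C=C1C[C@]23C[C@@]1([O-])CC[C@H]2[C@@](CCCCl)(C(=O)OCC[Si](C)(C)C)[C@@H](CC(=O)OCC[Si](C)(C)C)[C@@H]3CO[Si](C(C)C)(C(C)C)C(C)C | intermediate (not isolated)
23 | ABCD diester: ring A closed and trans-fused, 4α-H, 4β-ester (C19), 10α-ester (C20), both 2-(trimethylsilyl)ethyl, 5β-H, 13-OH, 6β-CH2OTIPS | C=C1C[C@]23C[C@@]1(O)CC[C@H]2[C@]1(C(=O)OCC[Si](C)(C)C)CCC[C@H](C(=O)OCC[Si](C)(C)C)[C@H]1[C@@H]3CO[Si](C(C)C)(C(C)C)C(C)C | intermediate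
24 | methylated ABCD diester: 19,20-bis[2-(trimethylsilyl)ethyl] ester of the target triacid skeleton in which C7 is CH2OTIPS (4β-CH3, 4α-ester, 10α-ester, 13-OH) | C=C1C[C@]23C[C@@]1(O)CC[C@H]2[C@]1(C(=O)OCC[Si](C)(C)C)CCC[C@@](C)(C(=O)OCC[Si](C)(C)C)[C@H]1[C@@H]3CO[Si](C(C)C)(C(C)C)C(C)C | intermediate
25 | 7,13-dihydroxy 19,20-diacid: the target gibberellin in which C7 is CH2OH | C=C1C[C@]23C[C@@]1(O)CC[C@H]2[C@]1(C(=O)O)CCC[C@@](C)(C(=O)O)[C@H]1[C@@H]3CO | intermediate
26 | target gibberellin: ent-13-hydroxygibberell-16-ene-7,19,20-trioic acid (4β-methyl; carboxyl groups C19 on C4α, C20 on C10α and C7 on C6β; 13-OH; 16(17)-methylene) | C=C1C[C@]23C[C@@]1(O)CC[C@H]2[C@]1(C(=O)O)CCC[C@@](C)(C(=O)O)[C@H]1[C@@H]3C(=O)O | target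

Total step count: 15. Longest linear sequence: 14 steps (steps 1–4 and 6–15, from 1 to 26).

Steps most likely to fail

Step 12 (key step). Proton transfer between the hindered C10 enolate and the C4 methylene before C-alkylation, intermolecular alkylation of the C4 enolate by unreacted 20, and slow displacement of chloride could each erode the one-flask sequence. The fallback sets out from 18 and comes back at 23. The coupling of 18, 19 and 20 is stopped after the alkylation stage and worked up to give the neutral 10β-(3-chloropropyl) diester F1, from which excess 20 is removed. The chloride is exchanged for iodide (NaI, acetone, reflux; Finkelstein reaction) to give the 10β-(3-iodopropyl) diester F2. The ring is then closed in a separate operation with KN(SiMe3)2 in THF at −78 → 0 °C, which should give 23.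

Step 6. The hindered β,β-disubstituted enone may react too slowly, so that polymerisation of the diene or loss of the silyl enol ether takes over. The fallback sets out from 9 (with 11) and comes back at 12 by a stepwise ionic annulation. A Mukaiyama–Michael addition catalysed by tBuMe2SiNTf2 (CH2Cl2, −78 °C) joins the diene terminus to C8 with silyl transfer and should give the C10 silyl enol ether carrying the 8α-(2-oxobut-3-enyl) chain F3. A second, intramolecular Mukaiyama–Michael addition of C9 to the vinyl ketone (Me2AlCl, CH2Cl2, −40 °C) then closes ring C and gives 12.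

Step 13. Deprotonation of the hindered axial hydrogen on C4 may be slow, and under more forcing conditions the C13 alkoxide may be O-methylated. The fallback sets out from 23 and comes back at 25. The tertiary alcohol is silylated (Me3SiOTf, 2,6-lutidine, CH2Cl2, −78 °C) to give the 13-O-trimethylsilyl ether of 23 F4. This is methylated with KN(SiMe3)2 and MeI in THF/DMPU to give the 13-O-trimethylsilyl ether of 24 F5. F5 is submitted to the conditions of step 14, where Bu4NF removes the trimethylsilyl ether together with the other silyl groups and gives 25.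

Further compounds

F1 | step 12 | neutral diester with 10β-(3-chloropropyl), 10α-ester, 5α-CH2CO2CH2CH2SiMe3, 13-OH (protonated form of 22) | C=C1C[C@]23C[C@@]1(O)CC[C@H]2[C@@](CCCCl)(C(=O)OCC[Si](C)(C)C)[C@@H](CC(=O)OCC[Si](C)(C)C)[C@@H]3CO[Si](C(C)C)(C(C)C)C(C)C
F2 | step 12 | 10β-(3-iodopropyl) analogue of F1 | C=C1C[C@]23C[C@@]1(O)CC[C@H]2[C@@](CCCI)(C(=O)OCC[Si](C)(C)C)[C@@H](CC(=O)OCC[Si](C)(C)C)[C@@H]3CO[Si](C(C)C)(C(C)C)C(C)C
F3 | step 6 | cyclopentenyl silyl ether: C9=C10–OTBS, C8 with β-propargyl and α-CH2C(=O)CH=CH2, 6β-CH2OTIPS | C#CC[C@]1(CC(=O)C=C)C=C(O[Si](C)(C)C(C)(C)C)C[C@@H]1CO[Si](C(C)C)(C(C)C)C(C)C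
F4 | step 13 | 13-O-trimethylsilyl ether of 23 | C=C1C[C@]23C[C@@]1(O[Si](C)(C)C)CC[C@H]2[C@]1(C(=O)OCC[Si](C)(C)C)CCC[C@H](C(=O)OCC[Si](C)(C)C)[C@H]1[C@@H]3CO[Si](C(C)C)(C(C)C)C(C)C
F5 | step 13 | 13-O-trimethylsilyl ether of 24 | C=C1C[C@]23C[C@@]1(O[Si](C)(C)C)CC[C@H]2[C@]1(C(=O)OCC[Si](C)(C)C)CCC[C@@](C)(C(=O)OCC[Si](C)(C)C)[C@H]1[C@@H]3CO[Si](C(C)C)(C(C)C)C(C)C
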